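Numbering: bicyclo[3.3.1]nonane with bridgeheads C1 and C5 and ketone bridge C9. Ring A is C1-C2-C3(aroyl)-C4-C5-C9 and ring B is C1-C8-C7-C6-C5-C9. The enabling feature is the C1-C8 bond between two quaternary carbons of ring B, with the prenylated C7 beside it. Without that bond, C6-C7=C8 is an (E)-trisubstituted allylic chain on C5 of a dearomatized acylphloroglucinol (ring A), and its C1 enol carbon lies within reach of C8.
Cuts, in retrosynthetic order: the O-tosyl bond; three isopropylidene caps (metathesis) and the fourth on the C8 arm (Wittig); C7-allyl (radical); C1-C8 together with C7-I (key step); C5-C6 (allylic alkylation); two ring A-allyl bonds; the aryl ketone bond.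
Forward: ring A is phloroglucinol, acylated once and C-allylated twice. A seven-carbon unit cut from geraniol is joined at C5 with loss of aromaticity, iodine closes ring B, C7 is allylated and the side chains are completed.
Stereochemistry: C5 comes from a chiral palladium catalyst. C1, C8 and C7 follow from C5, from the E geometry inherited from geraniol and from a chair transition state with anti addition. C7 is set again by radical allylation on the exo face.
The C8 arm travels as CH2CH2CH(OMe)2. An alkene there would form a hex-5-enyl system with the C7 radical, whose 5-exo closure is faster than allyl transfer, and it would offer iodine one more site. The phenol travels as its tosylate, which unlike a silyl ether survives AlCl3 and aqueous KOH.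

Key step: step 8

Assumption: the ligand enantiomer that gives the (S) centre at C5 is meant; both antipodes are commercial.
Assumption: enolised tricarbonyl compounds are drawn as one tautomer, and the CIP descriptors refer to that drawing.

Step 1
Reactants: 1 3-hydroxybenzoic acid
Product: 2 3-(tosyloxy)benzoic acid, i.e. 3-(4-methylbenzenesulfonyloxy)benzoic acid
Conditions: TsCl, NaOH, THF/H2O, 0 °C to rt; then aq HCl
Reagents that add atoms: p-toluenesulfonyl chloride, Cc1ccc(cc1)S(=O)(=O)Cl
Why: Schotten-Baumann O-sulfonylation of the phenoxide, in which any mixed anhydride at the carboxylate is hydrolysed by the aqueous base, gives an aryl sulfonate that tolerates Lewis acid, cold aqueous base, iodine, stannyl radicals and ruthenium carbenes.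

Step 2
Reactants: 2 3-(tosyloxy)benzoic acid; 3 phloroglucinol
Product: 5 3-(2,4,6-trihydroxybenzoyl)phenyl 4-methylbenzenesulfonate, via 3-(tosyloxy)benzoyl chloride 4 (not isolated)
Conditions: (COCl)2, DMF (cat.), CH2Cl2, rt, evaporation; then 3, AlCl3 (4 equiv), CH2Cl2/PhNO2, 0 to 40 °C; ice/aq HCl
Reagents that add atoms: oxalyl chloride, O=C(Cl)C(=O)Cl (supplies the chlorine of 4; nothing from it stays in 5)
Why: Friedel-Crafts acylation of the very electron-rich arene should stop after one acylation because the chelated ketone deactivates the ring, and the sulfonate ester is inert to AlCl3 at this temperature.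

Step 3
Reactants: 5 3-(2,4,6-trihydroxybenzoyl)phenyl 4-methylbenzenesulfonate; 6 allyl bromide
Product: 7 3-(3,5-diallyl-2,4,6-trihydroxybenzoyl)phenyl 4-methylbenzenesulfonate
Conditions: allyl bromide (2.1 equiv), KOH (aq), H2O, 0 °C
Reagents that add atoms: allyl bromide (6), C=CCBr
Why: C-alkylation of the ambident phloroglucinolate in water, where hydrogen bonding to oxygen steers the soft allylic halide to the two equivalent free ring carbons, is the standard route to 3,5-dialkenyl acylphloroglucinols, and the tosylate is stable to cold dilute base.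

Step 4
Reactants: 8 geraniol
Product: 9 geranyl methyl carbonate, (E)-3,7-dimethylocta-2,6-dienyl methyl carbonate
Conditions: ClCO2Me, pyridine, CH2Cl2, 0 °C
Reagents that add atoms: methyl chloroformate, COC(=O)Cl
Why: O-acylation of the primary allylic alcohol installs the leaving group for the later allylic alkylation and leaves the E alkene of the natural alcohol untouched.

Step 5
Reactants: 9 geranyl methyl carbonate
Product: 11 (E)-methyl 3-methyl-6-oxohex-2-enyl carbonate, via secondary ozonide 10 (not isolated)
Conditions: O3 (1.0 equiv), CH2Cl2, -78 °C; then PPh3, -78 °C to rt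
Reagents that add atoms: ozone, [O-][O+]=O
Why: In this selective ozonolysis the distal isopropylidene alkene is clearly more electron-rich than the alkene carrying the allylic carbonate, so one equivalent of ozone should cleave only the former, as is known for geranyl esters.

Step 6
Reactants: 11 (E)-methyl 3-methyl-6-oxohex-2-enyl carbonate
Product: 12 (E)-6,6-dimethoxy-3-methylhex-2-enyl methyl carbonate
Conditions: HC(OMe)3, PPTS (cat.), MeOH, rt; NaHCO3
Reagents that add atoms: trimethyl orthoformate, COC(OC)OC; methanol, CO
Why: Acid-catalysed acetalization driven by the orthoformate as water scavenger masks the aldehyde under conditions too mild to ionise the primary allylic carbonate.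

Step 7
Reactants: 7 3-(3,5-diallyl-2,4,6-trihydroxybenzoyl)phenyl 4-methylbenzenesulfonate; 12 (E)-6,6-dimethoxy-3-methylhex-2-enyl methyl carbonate
Product: 13 (6S)-2,6-diallyl-6-[(2E)-6,6-dimethoxy-3-methylhex-2-enyl]-3,5-dihydroxy-4-[3-(tosyloxy)benzoyl]cyclohexa-2,4-dien-1-one. In target numbering this is C9(=O)-C1(allyl)=C2(OH)-C3(aroyl)=C4(OH)-C5, with C5 (S) bearing allyl and the chain C6-C7=C8.
Conditions: Pd2(dba)3·CHCl3 (2.5 mol %), trans-N,N'-bis(2-diphenylphosphinobenzoyl)cyclohexane-1,2-diamine (6 mol %) of the handedness that delivers (S)-13, degassed CH2Cl2, 0 °C to rt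
Reagents that add atoms: none
Why: Proposed new method: zerovalent palladium ionises 12 to a 1,1-disubstituted π-allyl complex, the methoxide released with CO2 deprotonates 7, and the soft ring carbon attacks the unhindered CH2 terminus; this gives the linear product with E geometry kept, because syn/anti exchange would need a tertiary σ-palladium species, O-allylation is reversible under the catalyst, C3 is blocked by the aroyl group, and the chiral pocket selects between the enantiotopic faces at C5 and so creates the C5 centre. The closest known reactions (all Tsuji-Trost allylations) are the racemic palladium-catalysed dearomative allylation of phloroglucinol derivatives, the asymmetric allylic dearomatization of naphthols and the asymmetric linear geranylation of oxindoles with this ligand family; enantioselection on an acylphloroglucinol has not been shown.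

Step 8
Reactants: 13 the dearomatized dienone of step 7
Product: 14 (1S,5S,7R,8R)-1,5-diallyl-8-(3,3-dimethoxypropyl)-4-hydroxy-7-iodo-8-methyl-3-[3-(tosyloxy)benzoyl]bicyclo[3.3.1]non-3-ene-2,9-dione (on the ring B chair, iodine and the acetal arm are equatorial and the methyl is axial)
Conditions: I2 (1.1 equiv), KI (3 equiv), KHCO3 (3 equiv), THF/H2O, 0 °C to rt, dark
Reagents that add atoms: iodine, II
Why: Iodine adds reversibly to C7=C8, the only trisubstituted and therefore most electron-rich alkene of 13, and the enolate made by bicarbonate opens the iodonium ion through carbon C1 at the tertiary terminus C8, which forms C1-C8 and leaves C7-I. The closest known reaction is the iodonium-induced carbocyclization (I2, KI, KHCO3) of dearomatized prenylated phloroglucinols to 7-iodobicyclo[3.3.1]nonanes, a halonium-triggered cation-olefin cyclization. Ring B (C1, C8, C7, C6, C5, C9) closes 6-endo-trig in the Markovnikov sense through a chair. C8 can reach C1 only on the face of ring A that carries C6, so C5 fixes C1; in that chair the E geometry places the acetal arm equatorial and the methyl axial on C8, and backside opening of the iodonium ion leaves iodine equatorial on C7. The step needs C1 over C3, carbon over oxygen and C7=C8 over the allyl groups: C3 is the hindered, least nucleophilic centre of the aroyl triketone, the allyl groups are monosubstituted alkenes that meet barely more than one equivalent of iodine, and the C8 arm carries no alkene at all. Ethers formed through O4 or O9 hold an excellent enolate leaving group next to C-I, so iodide can return them to 13, whereas the C-C bond is permanent.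

Step 9
Reactants: 14 the C7 iodide of step 8
Product: 15 (1S,5S,7R,8S)-1,5,7-triallyl-8-(3,3-dimethoxypropyl)-4-hydroxy-8-methyl-3-[3-(tosyloxy)benzoyl]bicyclo[3.3.1]non-3-ene-2,9-dione (C7 allyl equatorial)
Conditions: allyltributylstannane (10 equiv, about 2 M), AIBN (portions), PhH, 80 °C
Reagents that add atoms: allyltributylstannane, C=CC[Sn](CCCC)(CCCC)CCCC
Why: In this Keck radical allylation the planar C7 radical should take up the stannane on its open exo face, because the endo face looks into ring A; this restores the equatorial substituent, and no 5-exo closure can outrun the transfer because the C8 arm has no alkene and the bridgehead allyl groups are held out of reach.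

Step 10
Reactants: 15 the triallyl acetal of step 9
Product: 16 (1S,5S,7R,8S)-1,5,7-triallyl-4-hydroxy-8-methyl-8-(3-oxopropyl)-3-[3-(tosyloxy)benzoyl]bicyclo[3.3.1]non-3-ene-2,9-dione
Conditions: 1 M HCl, THF, rt
Reagents that add atoms: water, O
Why: Acid hydrolysis of the dimethyl acetal is run while all alkenes are still monosubstituted and cannot be protonated by dilute acid, the tosylate is acid-stable, and any tributylstannyl enol ether carried over from step 9 is cleaved as well.

Step 11
Reactants: 16 the aldehyde of step 10
Product: 17 (1S,5S,7R,8S)-1,5,7-triallyl-4-hydroxy-8-methyl-8-(4-methylpent-3-enyl)-3-[3-(tosyloxy)benzoyl]bicyclo[3.3.1]non-3-ene-2,9-dione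
Conditions: i-PrPPh3I (3.5 equiv), n-BuLi (3.3 equiv), THF, 0 °C; then 16, -78 to 0 °C; aq NH4Cl, dilute HCl
Reagents that add atoms: isopropyltriphenylphosphonium iodide, CC(C)[P+](c1ccccc1)(c1ccccc1)c1ccccc1.[I-]
Why: In this Wittig olefination the first equivalent of ylide turns the acidic enol into an enolate that shields C2, C4 and the aroyl carbonyl, and C9 between two quaternary carbons is inert, so only the unhindered aldehyde should react.

Step 12
Reactants: 17 the triallyl compound of step 11
Product: 18 (1S,5S,7R,8S)-4-hydroxy-8-methyl-1,5,7-tris(3-methylbut-2-enyl)-8-(4-methylpent-3-enyl)-3-[3-(tosyloxy)benzoyl]bicyclo[3.3.1]non-3-ene-2,9-dione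
Conditions: second-generation Grubbs catalyst, (H2IMes)(PCy3)Cl2Ru=CHPh (10 mol %), 2-methylbut-2-ene/CH2Cl2, 40 °C, sealed tube
Reagents that add atoms: 2-methylbut-2-ene, CC=C(C)C
Why: Threefold olefin cross-metathesis of allyl to prenyl groups in a large excess of the trisubstituted partner is the established end game for this family, and the trisubstituted alkene already on the C8 arm can only undergo degenerate exchange.

Step 13
Reactants: 18 the O-tosyl derivative of the target
Product: 19 CNP0406274.2, (1S,5S,7R,8S)-4-hydroxy-3-(3-hydroxybenzoyl)-8-methyl-1,5,7-tris(3-methylbut-2-enyl)-8-(4-methylpent-3-enyl)bicyclo[3.3.1]non-3-ene-2,9-dione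
Conditions: KOH (10 equiv), 1,4-dioxane/H2O, 80 °C; then cold 1 M HCl
Reagents that add atoms: none
Why: Alkaline hydrolysis of the aryl sulfonate (hydroxide attacks sulfur) frees the phenol while the triketone rests as its enolate, which blocks retro-Claisen cleavage; no stereocentre is alpha to an enolisable carbonyl, and an alcohol-free medium avoids forming an alkyl tosylate that could alkylate the product.

Compound list
1 | 3-hydroxybenzoic acid | OC(=O)c1cccc(O)c1 | starting material
2 | 3-(tosyloxy)benzoic acid | Cc1ccc(cc1)S(=O)(=O)Oc1cccc(c1)C(=O)O | intermediate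
3 | phloroglucinol | Oc1cc(O)cc(O)c1 | starting material
4 | 3-(tosyloxy)benzoyl chloride | Cc1ccc(cc1)S(=O)(=O)Oc1cccc(c1)C(=O)Cl | intermediate
5 | 3-(2,4,6-trihydroxybenzoyl)phenyl 4-methylbenzenesulfonate | Cc1ccc(cc1)S(=O)(=O)Oc1cccc(c1)C(=O)c1c(O)cc(O)cc1O | intermediate
6 | allyl bromide | C=CCBr | starting material
7 | 3-(3,5-diallyl-2,4,6-trihydroxybenzoyl)phenyl 4-methylbenzenesulfonate | Cc1ccc(cc1)S(=O)(=O)Oc1cccc(c1)C(=O)c1c(O)c(CC=C)c(O)c(CC=C)c1O | intermediate
8 | geraniol | CC(C)=CCC/C(C)=C/CO | starting material
9 | geranyl methyl carbonate | CC(C)=CCC/C(C)=C/COC(=O)OC | intermediate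
10 | secondary ozonide of 9 at the distal alkene (racemic 1,2,4-trioxolane) | COC(=O)OC/C=C(\C)CCC1OOC(C)(C)O1 | intermediate
11 | (E)-methyl 3-methyl-6-oxohex-2-enyl carbonate | COC(=O)OC/C=C(\C)CCC=O | intermediate
12 | (E)-6,6-dimethoxy-3-methylhex-2-enyl methyl carbonate | COC(=O)OC/C=C(\C)CCC(OC)OC | intermediate
13 | (6S)-2,6-diallyl-6-[(2E)-6,6-dimethoxy-3-methylhex-2-enyl]-3,5-dihydroxy-4-[3-(tosyloxy)benzoyl]cyclohexa-2,4-dien-1-one | COC(OC)CC/C(C)=C/C[C@]2(CC=C)C(=O)C(CC=C)=C(O)C(C(=O)c1cccc(OS(=O)(=O)c3ccc(C)cc3)c1)=C2O | intermediate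
14 | (1S,5S,7R,8R)-1,5-diallyl-8-(3,3-dimethoxypropyl)-4-hydroxy-7-iodo-8-methyl-3-[3-(tosyloxy)benzoyl]bicyclo[3.3.1]non-3-ene-2,9-dione | COC(OC)CC[C@@]1(C)[C@H](I)C[C@]2(CC=C)C(=O)[C@@]1(CC=C)C(=O)C(C(=O)c1cccc(OS(=O)(=O)c3ccc(C)cc3)c1)=C2O | intermediate
15 | (1S,5S,7R,8S)-1,5,7-triallyl-8-(3,3-dimethoxypropyl)-4-hydroxy-8-methyl-3-[3-(tosyloxy)benzoyl]bicyclo[3.3.1]non-3-ene-2,9-dione | COC(OC)CC[C@@]1(C)[C@H](CC=C)C[C@]2(CC=C)C(=O)[C@@]1(CC=C)C(=O)C(C(=O)c1cccc(OS(=O)(=O)c3ccc(C)cc3)c1)=C2O | intermediate
16 | (1S,5S,7R,8S)-1,5,7-triallyl-4-hydroxy-8-methyl-8-(3-oxopropyl)-3-[3-(tosyloxy)benzoyl]bicyclo[3.3.1]non-3-ene-2,9-dione | O=CCC[C@@]1(C)[C@H](CC=C)C[C@]2(CC=C)C(=O)[C@@]1(CC=C)C(=O)C(C(=O)c1cccc(OS(=O)(=O)c3ccc(C)cc3)c1)=C2O | intermediate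
17 | (1S,5S,7R,8S)-1,5,7-triallyl-4-hydroxy-8-methyl-8-(4-methylpent-3-enyl)-3-[3-(tosyloxy)benzoyl]bicyclo[3.3.1]non-3-ene-2,9-dione | CC(C)=CCC[C@@]1(C)[C@H](CC=C)C[C@]2(CC=C)C(=O)[C@@]1(CC=C)C(=O)C(C(=O)c1cccc(OS(=O)(=O)c3ccc(C)cc3)c1)=C2O | intermediate
18 | (1S,5S,7R,8S)-4-hydroxy-8-methyl-1,5,7-tris(3-methylbut-2-enyl)-8-(4-methylpent-3-enyl)-3-[3-(tosyloxy)benzoyl]bicyclo[3.3.1]non-3-ene-2,9-dione | CC(C)=CCC[C@@]1(C)[C@H](CC=C(C)C)C[C@]2(CC=C(C)C)C(=O)[C@@]1(CC=C(C)C)C(=O)C(C(=O)c1cccc(OS(=O)(=O)c3ccc(C)cc3)c1)=C2O | intermediate
19 | CNP0406274.2, (1S,5S,7R,8S)-4-hydroxy-3-(3-hydroxybenzoyl)-8-methyl-1,5,7-tris(3-methylbut-2-enyl)-8-(4-methylpent-3-enyl)bicyclo[3.3.1]non-3-ene-2,9-dione | CC(C)=CCC[C@@]1(C)[C@H](CC=C(C)C)C[C@]2(CC=C(C)C)C(=O)[C@@]1(CC=C(C)C)C(=O)C(C(=O)c1cccc(O)c1)=C2O | target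

Total steps: 13. Longest linear sequence: 10 (steps 1-3 and 7-13 from 1, or equally steps 4-6 and 7-13 from 8).

Steps most likely to fail

Step 7. The catalyst may discriminate poorly between the enantiotopic faces at C5, because the new bond forms at the far, unsubstituted end of the π-allyl unit. The product may also re-ionise, driven by rearomatization, which would erode the enantiomeric purity and scramble allyl against the long chain, and a second alkylation at C1 may set in. The fallback sets out from 7 and 12. The same coupling with the achiral catalyst Pd(PPh3)4 in THF, a known racemic dearomative allylation, gives the racemic dienone F1. This is separated by preparative chromatography on a chiral stationary phase into 13 and its (6R) mirror image F2. The route is rejoined at 13.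

Step 8. The iodonium ion may be captured by an enol oxygen (O4 or O9) or by water faster than by the hindered carbon C1. A boat-like closure may lower the selectivity at C8, and surplus iodine may start iodoetherification at the allyl groups. The fallback sets out from 13 and replaces the kinetically controlled halonium capture in base by a selenium-triggered closure under equilibrating acid. N-(phenylseleno)phthalimide with ZnI2 in CH2Cl2 is followed by anhydrous p-TsOH. Under these conditions seleniranium formation and O-capture are reversible, and alkenyl 1,3-dicarbonyl compounds are known to end as carbocycles. This forms the same C1-C8 bond and gives the 7-phenylselanyl bicycle F3. Its C-Se bond is homolysed by the stannyl radical under the conditions of step 9, so the route is rejoined at 15.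

Step 12. Ring-closing metathesis between neighbouring allyl groups (seven-membered rings across C1/C7 or C5/C7) may compete with the exchange. Chelation of ruthenium by the free enol may slow the catalyst, and incomplete exchange would leave partly prenylated material. The fallback sets out from 16 and avoids metathesis altogether. Lemieux-Johnson cleavage (OsO4 cat., NaIO4, 2,6-lutidine, dioxane/H2O) of the three terminal alkenes gives the tetraaldehyde F4, in which the bridgehead CH2CHO groups may rest as lactols with the enol. Excess isopropylidenetriphenylphosphorane, made as in step 11, converts all four aldehydes at once, so the route is rejoined at 18 and 17 is bypassed.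

Further compounds
F1 | step 7 | racemic 2,6-diallyl-6-[(2E)-6,6-dimethoxy-3-methylhex-2-enyl]-3,5-dihydroxy-4-[3-(tosyloxy)benzoyl]cyclohexa-2,4-dien-1-one | COC(OC)CC/C(C)=C/CC2(CC=C)C(=O)C(CC=C)=C(O)C(C(=O)c1cccc(OS(=O)(=O)c3ccc(C)cc3)c1)=C2O
F2 | step 7 | (6R) enantiomer of 13 | COC(OC)CC/C(C)=C/C[C@@]2(CC=C)C(=O)C(CC=C)=C(O)C(C(=O)c1cccc(OS(=O)(=O)c3ccc(C)cc3)c1)=C2O
F3 | step 8 | (1S,5S,7R,8R)-1,5-diallyl-8-(3,3-dimethoxypropyl)-4-hydroxy-8-methyl-7-(phenylselanyl)-3-[3-(tosyloxy)benzoyl]bicyclo[3.3.1]non-3-ene-2,9-dione | COC(OC)CC[C@@]1(C)[C@H]([Se]c3ccccc3)C[C@]2(CC=C)C(=O)[C@@]1(CC=C)C(=O)C(C(=O)c1cccc(OS(=O)(=O)c3ccc(C)cc3)c1)=C2O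
F4 | step 12 | 4-hydroxy-8-methyl-1,5,7-tris(2-oxoethyl)-8-(3-oxopropyl)-3-[3-(tosyloxy)benzoyl]bicyclo[3.3.1]non-3-ene-2,9-dione, same spatial arrangement as 16 | O=CCC[C@@]1(C)[C@H](CC=O)C[C@]2(CC=O)C(=O)[C@@]1(CC=O)C(=O)C(C(=O)c1cccc(OS(=O)(=O)c3ccc(C)cc3)c1)=C2O
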